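**Retrosynthetic overview**

1. Structural feature: in the cis-fused 3,7-dioxabicyclo[3.3.0]octane the syringyl-bearing O–CH(Ar) carbon is bonded to a bridgehead carbon whose other ring neighbour is a CH2–O. If that CH2 is taken back to a lactone C=O, the bridgehead becomes the α-carbon of a γ-lactone, and the syringyl carbon lies five atoms away (bridgehead, second bridgehead, CH2, O, CH2Ar) as a plain arylmethyl ether C–H.
2. Late disconnections: the arylglycerol side chain at its C7–C8 bond (auxiliary-controlled glycolate aldol) and at the aryl O–C8 bond (alkylation of the freed syringyl phenol with a haloacetyl imide).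
3. Core disconnections: guaiacyl oxolane C–O bond (lactone reduction, mesylate closure); bridgehead–benzylic C–C bond (rhodium carbenoid C–H insertion of an α-diazo lactone); trans γ-lactone (oxidative lactonisation); anti homoallylic alcohol (catalytic allylboration of O-benzylvanillin with an E allylboronate that already carries the syringylmethyl ether).
4. Ring order: γ-lactone first, syringyl oxolane second (fused onto the lactone), then the lactone is reduced and re-closed as the guaiacyl oxolane; the side chain is attached last.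
5. Stereocontrol: the allylboration sets the guaiacyl carbon and its bridgehead, the C–H insertion relays these to the second bridgehead and the endo syringyl carbon, and the (S)-4-benzyloxazolidinone sets the threo side chain.

Key step: step 10

Assumption: the (R)-enantiomer of the phosphoric acid in step 5 is taken to give the 1R carbinol, by analogy with its allylborations of aryl aldehydes; if the sense proves opposite, the (S)-catalyst is used and nothing else changes.

Abbreviations used in names: ArG = 4-benzyloxy-3-methoxyphenyl; ArS = 3,5-dimethoxy-4-(triisopropylsilyloxy)phenyl; Xc = (S)-4-benzyl-2-oxooxazolidin-3-yl; FFO = 4-[(1S,3aS,4R,6aS)-4-(4-benzyloxy-3-methoxyphenyl)tetrahydro-1H,3H-furo[3,4-c]furan-1-yl]-2,6-dimethoxyphenoxy.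

**Route**

Step 1
Reactants: 1 syringaldehyde (4-hydroxy-3,5-dimethoxybenzaldehyde)
Product: 2 3,5-dimethoxy-4-(triisopropylsilyloxy)benzaldehyde
Conditions: iPr3SiCl, imidazole, DMF, rt
Reagents that add atoms: triisopropylsilyl chloride, CC(C)[Si](Cl)(C(C)C)C(C)C
Why: Imidazole-promoted silylation of the hindered phenol masks the only acidic OH with a group that tolerates base, hydride and carbenoid chemistry and is later removed by fluoride.

Step 2
Reactants: 2 3,5-dimethoxy-4-(triisopropylsilyloxy)benzaldehyde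
Product: 3 3,5-dimethoxy-4-(triisopropylsilyloxy)benzyl alcohol
Conditions: NaBH4, THF–EtOH, 0 °C
Reagents that add atoms: none
Why: Chemoselective borohydride reduction of the aryl aldehyde gives the benzylic alcohol and leaves the aryl silyl ether intact.

Step 3
Reactants: 3 3,5-dimethoxy-4-(triisopropylsilyloxy)benzyl alcohol; 4 (E)-1,4-dibromobut-2-ene (fourfold excess)
Product: 5 (E)-1-bromo-4-(ArS-methoxy)but-2-ene
Conditions: Ag2O, 4 Å MS, CH2Cl2, rt, dark
Reagents that add atoms: none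
Why: Ag2O-promoted Williamson etherification with an excess of the symmetrical allylic dibromide should give the mono-ether under neutral conditions that spare the aryl silyl ether, with the E geometry carried over.

Step 4
Reactants: 5 (E)-1-bromo-4-(ArS-methoxy)but-2-ene
Product: 6 (E)-2-[4-(ArS-methoxy)but-2-enyl]-4,4,5,5-tetramethyl-1,3,2-dioxaborolane
Conditions: B2pin2, Pd2(dba)3 (1 mol%, zerovalent palladium), THF, 60 °C
Reagents that add atoms: bis(pinacolato)diboron, CC1(C)OB(OC1(C)C)B1OC(C)(C)C(C)(C)O1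
Why: Palladium-catalysed borylation of the allylic bromide runs through a syn π-allyl complex that is borylated at the less substituted terminus, which gives the linear E allylboronate.

Step 5
Reactants: 6 (E)-allylboronate; 7 4-benzyloxy-3-methoxybenzaldehyde (O-benzylvanillin)
Product: 9 (1R,2S)-1-ArG-2-[(ArS-methoxy)methyl]but-3-en-1-ol, via pinacol borate ester 8 (not isolated)
Conditions: (R)-3,3'-bis(2,4,6-triisopropylphenyl)-1,1'-binaphthyl-2,2'-diyl hydrogen phosphate (5 mol%), 4 Å MS, toluene, −30 °C; aq. NaHCO3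
Reagents that add atoms: none
Why: In this chiral phosphoric acid catalysed allylboration the acid hydrogen-bonds to a boronate oxygen and fixes the aldehyde face in a closed chair (Zimmerman–Traxler) transition state, so the E boronate delivers the anti diad and the catalyst sets C1 as R, from which C2 (S) follows.

Step 6
Reactants: 9 (1R,2S)-homoallylic alcohol
Product: 11 (1R,2S)-1-ArG-2-[(ArS-methoxy)methyl]butane-1,4-diol, via B-alkyl-9-BBN adduct 10 (not isolated)
Conditions: 9-BBN (9-borabicyclo[3.3.1]nonane, 3 equiv), THF, 0 °C to rt; 30% H2O2, aq. NaOAc, 0 °C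
Reagents that add atoms: hydrogen peroxide, OO
Why: Anti-Markovnikov hydroboration of the terminal vinyl group with the bulky borane (excess to cover the free hydroxyl) and buffered oxidation of the C–B bond gives the primary alcohol without touching the stereocentres or the aryl silyl ether.

Step 7
Reactants: 11 (1R,2S)-1,4-diol
Product: 14 (4S,5R)-5-ArG-4-[(ArS-methoxy)methyl]dihydrofuran-2(3H)-one, via hydroxy aldehyde 12 (not isolated), via lactol 13 (not isolated)
Conditions: PhI(OAc)2 (2.5 equiv), TEMPO (0.2 equiv), CH2Cl2, rt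
Reagents that add atoms: none
Why: The nitroxyl-catalysed oxidation selects the primary alcohol, the aldehyde is trapped by the secondary hydroxyl as a five-membered lactol, and this is oxidised on to the γ-lactone with the trans C4/C5 centres unchanged.

Step 8
Reactants: 14 trans γ-lactone
Product: 16 (4S,5R)-5-ArG-4-[(ArS-methoxy)methyl]-3-(trifluoroacetyl)dihydrofuran-2(3H)-one (C3 epimers and enol), via lithium enolate 15 (not isolated)
Conditions: LiN(SiMe3)2, THF, −78 °C; CF3CO2CH2CF3, −78 °C; aq. NH4Cl; used crude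
Reagents that add atoms: 2,2,2-trifluoroethyl trifluoroacetate, O=C(OCC(F)(F)F)C(F)(F)F
Why: Claisen-type C-acylation of the lactone enolate with the activated trifluoroacetate activates the α-position for diazo transfer, and C4 and C5 are not acidic and keep their configuration.

Step 9
Reactants: 16 α-trifluoroacetyl lactone
Product: 17 (4S,5R)-5-ArG-3-diazo-4-[(ArS-methoxy)methyl]dihydrofuran-2(3H)-one
Conditions: MeSO2N3, Et3N, H2O (1 equiv), MeCN, rt
Reagents that add atoms: methanesulfonyl azide, CS(=O)(=O)N=[N+]=[N-]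
Why: In this Regitz-type detrifluoroacetylative diazo transfer the enolate adds to the sulfonyl azide and the adduct fragments with loss of the N-sulfonyl trifluoroacetamide to leave the α-diazo lactone.

Step 10
Reactants: 17 α-diazo lactone
Product: 18 (3R,3aS,6S,6aR)-3-ArG-6-ArS-tetrahydro-1H,3H-furo[3,4-c]furan-1-one (endo-ArS, exo-ArG)
Conditions: Rh2(OAc)4 (2 mol%, divalent rhodium), CH2Cl2, 40 °C, slow addition of 17; Et3N-washed silica
Reagents that add atoms: none
Why: Rh2(OAc)4 should expel N2 from 17 to give an electrophilic rhodium carbenoid at the lactone α-carbon, which inserts through a concerted, asynchronous three-centre transition state into one benzylic C–H bond of the arylmethyl ether and so forms the bridgehead–benzylic C–C bond. The closest known reaction type is the intramolecular dirhodium tetracarboxylate catalysed C–H insertion of α-diazo γ-butyrolactones into ether α-C–H bonds. The new oxolane closes in the 1,5 sense (carbenoid carbon, C4, CH2, O, benzylic carbon), and a five-membered ring annulated to a γ-lactone can only be cis-fused, so the existing C4 centre fixes the new bridgehead (6aR). The benzylic centre (6S) is set kinetically: of the two diastereotopic hydrogens, insertion into the one that leaves the aryl group under the concave face, away from the carboxylate wall of the catalyst, is preferred and gives the endo isomer. The step needs site selectivity over 1,2-hydride migration from C4 (butenolide) and over other C–H bonds; this is secured because the target bond is the only sp3 C–H bond in a 1,5 relationship and is made hydridic by the ether oxygen and the electron-rich aryl ring, while the trans C4/C5 arrangement keeps the guaiacyl group remote. Slow addition suppresses carbene dimerisation, and acid is excluded from here on so that the endo centre cannot epimerise to the exo,exo isomer.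

Step 11
Reactants: 18 endo,exo furofuranone
Product: 19 (R)-ArG-[(3S,4S,5S)-5-ArS-4-(hydroxymethyl)tetrahydrofuran-3-yl]methanol
Conditions: LiBH4, THF, 0 °C to rt; aq. NH4Cl
Reagents that add atoms: none
Why: Hydride reduction of the lactone gives the diol without breaking any bond at a stereocentre, so all four centres are retained.

Step 12
Reactants: 19 diol
Product: 21 (1R,3aS,4S,6aS)-1-ArG-4-ArS-tetrahydro-1H,3H-furo[3,4-c]furan, via primary mesylate 20 (not isolated)
Conditions: MeSO2Cl (1.05 equiv), Et3N, CH2Cl2, −20 °C to rt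
Reagents that add atoms: none
Why: Selective sulfonylation of the primary hydroxyl followed by intramolecular Williamson closure (5-exo-tet) by the secondary benzylic hydroxyl forms the second oxolane with retention at the guaiacyl carbon, because its C–O bond is never broken, and the basic medium protects the endo syringyl centre.

Step 13
Reactants: 21 protected epi-furofuran
Product: 22 4-[(1S,3aS,4R,6aS)-4-ArG-tetrahydro-1H,3H-furo[3,4-c]furan-1-yl]-2,6-dimethoxyphenol
Conditions: Bu4NF, THF, 0 °C; aq. NH4Cl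
Reagents that add atoms: none
Why: Fluoride cleaves the aryl Si–O bond selectively and frees the syringyl phenol, while the benzyl ether and the cyclic benzylic ethers are inert.

Step 14
Reactants: 22 syringyl phenol; 23 (S)-4-benzyl-3-(chloroacetyl)oxazolidin-2-one
Product: 25 FFO-CH2-C(=O)-Xc (aryloxyacetyl oxazolidinone), via iodoacetyl imide 24 (not isolated)
Conditions: Cs2CO3, NaI (0.1 equiv), MeCN, 0 °C to rt
Reagents that add atoms: none
Why: Williamson O-alkylation of the caesium phenoxide by the α-halo imide, accelerated by Finkelstein exchange to the iodide, should outrun attack at the imide carbonyls at low temperature and creates no stereocentre.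

Step 15
Reactants: 1 syringaldehyde
Product: 26 4-benzyloxy-3,5-dimethoxybenzaldehyde
Conditions: BnBr, K2CO3, DMF, 60 °C
Reagents that add atoms: benzyl bromide, BrCc1ccccc1
Why: Williamson benzylation of the phenol gives an aldehyde whose protecting group is removed together with the guaiacyl benzyl ether in the last step.

Step 16
Reactants: 25 aryloxyacetyl oxazolidinone; 26 4-benzyloxy-3,5-dimethoxybenzaldehyde
Product: 29 (2S,3R)-3-(4-benzyloxy-3,5-dimethoxyphenyl)-2-FFO-3-hydroxypropanoyl-Xc (syn aldol adduct), via boron enolate 27 (not isolated), via boron aldolate 28 (not isolated)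
Conditions: Bu2BOTf, iPr2NEt, CH2Cl2, −78 to 0 °C; 26, −78 to 0 °C; pH 7 buffer, MeOH, 30% H2O2, 0 °C
Reagents that add atoms: none
Why: In this Evans syn glycolate aldol, soft enolisation gives the Z boron enolate, which reacts through a closed chair transition state on the face opposite the 4-benzyl group of the auxiliary with the imide dipoles opposed, setting C2 as S and C3 as R independently of the remote bicycle.

Step 17
Reactants: 29 syn aldol adduct
Product: 30 (1R,2R)-1-(4-benzyloxy-3,5-dimethoxyphenyl)-2-FFO-propane-1,3-diol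
Conditions: LiBH4, THF, MeOH (1 equiv), 0 °C; aq. NH4Cl
Reagents that add atoms: none
Why: LiBH4 reduces the exocyclic imide carbonyl chemoselectively (reductive auxiliary cleavage) to the primary alcohol without retro-aldol, and the two new centres are untouched, C2 becoming R only through the change in substituent priorities.

Step 18
Reactants: 30 bis-benzyl ether diol
Product: 31 target CNP0317965.1, (1R,2R)-1-(4-hydroxy-3,5-dimethoxyphenyl)-2-{4-[(1S,3aS,4R,6aS)-4-(4-hydroxy-3-methoxyphenyl)tetrahydro-1H,3H-furo[3,4-c]furan-1-yl]-2,6-dimethoxyphenoxy}propane-1,3-diol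
Conditions: H2 (1 atm), 10% Pd/C (palladium on carbon, zerovalent palladium), EtOAc, rt, stopped at full debenzylation
Reagents that add atoms: none
Why: Hydrogenolysis of the two aryl benzyl ethers in a neutral solvent should be faster than cleavage of the benzylic C–O bonds of the oxolanes and of the secondary alcohol, so a short reaction should give the target with all six stereocentres intact.

**Compound list**

1 | syringaldehyde | COc1cc(C=O)cc(OC)c1O | starting material
2 | 3,5-dimethoxy-4-(triisopropylsilyloxy)benzaldehyde | COc1cc(C=O)cc(OC)c1O[Si](C(C)C)(C(C)C)C(C)C | intermediate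
3 | 3,5-dimethoxy-4-(triisopropylsilyloxy)benzyl alcohol | COc1cc(CO)cc(OC)c1O[Si](C(C)C)(C(C)C)C(C)C | intermediate
4 | (E)-1,4-dibromobut-2-ene | BrC/C=C/CBr | starting material
5 | (E)-1-bromo-4-{[3,5-dimethoxy-4-(triisopropylsilyloxy)benzyl]oxy}but-2-ene | COc1cc(COC/C=C/CBr)cc(OC)c1O[Si](C(C)C)(C(C)C)C(C)C | intermediate
6 | (E)-2-(4-{[3,5-dimethoxy-4-(triisopropylsilyloxy)benzyl]oxy}but-2-enyl)-4,4,5,5-tetramethyl-1,3,2-dioxaborolane | COc1cc(COC/C=C/CB2OC(C)(C)C(C)(C)O2)cc(OC)c1O[Si](C(C)C)(C(C)C)C(C)C | intermediate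
7 | 4-benzyloxy-3-methoxybenzaldehyde | COc1cc(C=O)ccc1OCc1ccccc1 | starting material
8 | pinacol borate ester of alcohol 9 (O-bound dioxaborolane) | COc1cc([C@H](OB2OC(C)(C)C(C)(C)O2)[C@@H](C=C)COCc2cc(OC)c(O[Si](C(C)C)(C(C)C)C(C)C)c(OC)c2)ccc1OCc1ccccc1 | intermediate
9 | (1R,2S)-1-(4-benzyloxy-3-methoxyphenyl)-2-({[3,5-dimethoxy-4-(triisopropylsilyloxy)benzyl]oxy}methyl)but-3-en-1-ol | COc1cc([C@H](O)[C@@H](C=C)COCc2cc(OC)c(O[Si](C(C)C)(C(C)C)C(C)C)c(OC)c2)ccc1OCc1ccccc1 | intermediate
10 | B-alkyl-9-borabicyclo[3.3.1]nonane adduct of 9 (boron on the terminal carbon) | COc1cc([C@H](O)[C@@H](CCB2C3CCCC2CCC3)COCc2cc(OC)c(O[Si](C(C)C)(C(C)C)C(C)C)c(OC)c2)ccc1OCc1ccccc1 | intermediate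
11 | (1R,2S)-1-(4-benzyloxy-3-methoxyphenyl)-2-({[3,5-dimethoxy-4-(triisopropylsilyloxy)benzyl]oxy}methyl)butane-1,4-diol | COc1cc([C@H](O)[C@@H](CCO)COCc2cc(OC)c(O[Si](C(C)C)(C(C)C)C(C)C)c(OC)c2)ccc1OCc1ccccc1 | intermediate
12 | (3S,4R)-4-(4-benzyloxy-3-methoxyphenyl)-3-({[3,5-dimethoxy-4-(triisopropylsilyloxy)benzyl]oxy}methyl)-4-hydroxybutanal | COc1cc([C@H](O)[C@@H](CC=O)COCc2cc(OC)c(O[Si](C(C)C)(C(C)C)C(C)C)c(OC)c2)ccc1OCc1ccccc1 | intermediate
13 | (4S,5R)-5-(4-benzyloxy-3-methoxyphenyl)-4-({[3,5-dimethoxy-4-(triisopropylsilyloxy)benzyl]oxy}methyl)tetrahydrofuran-2-ol (both anomers) | COc1cc([C@@H]2OC(O)C[C@H]2COCc2cc(OC)c(O[Si](C(C)C)(C(C)C)C(C)C)c(OC)c2)ccc1OCc1ccccc1 | intermediate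
14 | (4S,5R)-5-(4-benzyloxy-3-methoxyphenyl)-4-({[3,5-dimethoxy-4-(triisopropylsilyloxy)benzyl]oxy}methyl)dihydrofuran-2(3H)-one | COc1cc([C@@H]2OC(=O)C[C@H]2COCc2cc(OC)c(O[Si](C(C)C)(C(C)C)C(C)C)c(OC)c2)ccc1OCc1ccccc1 | intermediate
15 | lithium enolate of lactone 14 | COc1cc([C@@H]2OC(O[Li])=C[C@H]2COCc2cc(OC)c(O[Si](C(C)C)(C(C)C)C(C)C)c(OC)c2)ccc1OCc1ccccc1 | intermediate
16 | (4S,5R)-5-(4-benzyloxy-3-methoxyphenyl)-4-({[3,5-dimethoxy-4-(triisopropylsilyloxy)benzyl]oxy}methyl)-3-(trifluoroacetyl)dihydrofuran-2(3H)-one (C3 unspecified) | COc1cc([C@@H]2OC(=O)C(C(=O)C(F)(F)F)[C@H]2COCc2cc(OC)c(O[Si](C(C)C)(C(C)C)C(C)C)c(OC)c2)ccc1OCc1ccccc1 | intermediate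
17 | (4S,5R)-5-(4-benzyloxy-3-methoxyphenyl)-3-diazo-4-({[3,5-dimethoxy-4-(triisopropylsilyloxy)benzyl]oxy}methyl)dihydrofuran-2(3H)-one | COc1cc([C@@H]2OC(=O)C(=[N+]=[N-])[C@H]2COCc2cc(OC)c(O[Si](C(C)C)(C(C)C)C(C)C)c(OC)c2)ccc1OCc1ccccc1 | intermediate
18 | (3R,3aS,6S,6aR)-3-(4-benzyloxy-3-methoxyphenyl)-6-[3,5-dimethoxy-4-(triisopropylsilyloxy)phenyl]tetrahydro-1H,3H-furo[3,4-c]furan-1-one | COc1cc([C@@H]2OC(=O)[C@@H]3[C@H]2CO[C@@H]3c2cc(OC)c(O[Si](C(C)C)(C(C)C)C(C)C)c(OC)c2)ccc1OCc1ccccc1 | intermediate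
19 | (R)-(4-benzyloxy-3-methoxyphenyl){(3S,4S,5S)-5-[3,5-dimethoxy-4-(triisopropylsilyloxy)phenyl]-4-(hydroxymethyl)tetrahydrofuran-3-yl}methanol | COc1cc([C@H](O)[C@@H]2CO[C@H](c3cc(OC)c(O[Si](C(C)C)(C(C)C)C(C)C)c(OC)c3)[C@@H]2CO)ccc1OCc1ccccc1 | intermediate
20 | primary methanesulfonate of diol 19 | COc1cc([C@H](O)[C@@H]2CO[C@H](c3cc(OC)c(O[Si](C(C)C)(C(C)C)C(C)C)c(OC)c3)[C@@H]2COS(C)(=O)=O)ccc1OCc1ccccc1 | intermediate
21 | (1R,3aS,4S,6aS)-1-(4-benzyloxy-3-methoxyphenyl)-4-[3,5-dimethoxy-4-(triisopropylsilyloxy)phenyl]tetrahydro-1H,3H-furo[3,4-c]furan | COc1cc([C@@H]2OC[C@@H]3[C@H]2CO[C@@H]3c2cc(OC)c(O[Si](C(C)C)(C(C)C)C(C)C)c(OC)c2)ccc1OCc1ccccc1 | intermediate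
22 | 4-[(1S,3aS,4R,6aS)-4-(4-benzyloxy-3-methoxyphenyl)tetrahydro-1H,3H-furo[3,4-c]furan-1-yl]-2,6-dimethoxyphenol | COc1cc([C@@H]2OC[C@@H]3[C@H]2CO[C@@H]3c2cc(OC)c(O)c(OC)c2)ccc1OCc1ccccc1 | intermediate
23 | (S)-4-benzyl-3-(chloroacetyl)oxazolidin-2-one | O=C(CCl)N1[C@@H](Cc2ccccc2)COC1=O | starting material
24 | (S)-4-benzyl-3-(iodoacetyl)oxazolidin-2-one | O=C(CI)N1[C@@H](Cc2ccccc2)COC1=O | intermediate
25 | (S)-4-benzyl-3-({4-[(1S,3aS,4R,6aS)-4-(4-benzyloxy-3-methoxyphenyl)tetrahydro-1H,3H-furo[3,4-c]furan-1-yl]-2,6-dimethoxyphenoxy}acetyl)oxazolidin-2-one | COc1cc([C@@H]2OC[C@@H]3[C@H]2CO[C@@H]3c2cc(OC)c(OCC(=O)N3[C@@H](Cc4ccccc4)COC3=O)c(OC)c2)ccc1OCc1ccccc1 | intermediate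
26 | 4-benzyloxy-3,5-dimethoxybenzaldehyde | COc1cc(C=O)cc(OC)c1OCc1ccccc1 | intermediate
27 | Z di-n-butylboron enolate of imide 25 | COc1cc([C@@H]2OC[C@@H]3[C@H]2CO[C@@H]3c2cc(OC)c(O/C=C(\OB(CCCC)CCCC)N3[C@@H](Cc4ccccc4)COC3=O)c(OC)c2)ccc1OCc1ccccc1 | intermediate
28 | O-(di-n-butylboryl) aldolate of adduct 29 | COc1cc([C@@H]2OC[C@@H]3[C@H]2CO[C@@H]3c2cc(OC)c(O[C@H](C(=O)N3[C@@H](Cc4ccccc4)COC3=O)[C@H](OB(CCCC)CCCC)c3cc(OC)c(OCc4ccccc4)c(OC)c3)c(OC)c2)ccc1OCc1ccccc1 | intermediate
29 | (S)-4-benzyl-3-[(2S,3R)-3-(4-benzyloxy-3,5-dimethoxyphenyl)-2-{4-[(1S,3aS,4R,6aS)-4-(4-benzyloxy-3-methoxyphenyl)tetrahydro-1H,3H-furo[3,4-c]furan-1-yl]-2,6-dimethoxyphenoxy}-3-hydroxypropanoyl]oxazolidin-2-one | COc1cc([C@@H]2OC[C@@H]3[C@H]2CO[C@@H]3c2cc(OC)c(O[C@H](C(=O)N3[C@@H](Cc4ccccc4)COC3=O)[C@H](O)c3cc(OC)c(OCc4ccccc4)c(OC)c3)c(OC)c2)ccc1OCc1ccccc1 | intermediate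
30 | (1R,2R)-1-(4-benzyloxy-3,5-dimethoxyphenyl)-2-{4-[(1S,3aS,4R,6aS)-4-(4-benzyloxy-3-methoxyphenyl)tetrahydro-1H,3H-furo[3,4-c]furan-1-yl]-2,6-dimethoxyphenoxy}propane-1,3-diol | COc1cc([C@@H]2OC[C@@H]3[C@H]2CO[C@@H]3c2cc(OC)c(O[C@H](CO)[C@H](O)c3cc(OC)c(OCc4ccccc4)c(OC)c3)c(OC)c2)ccc1OCc1ccccc1 | intermediate
31 | CNP0317965.1, (1R,2R)-1-(4-hydroxy-3,5-dimethoxyphenyl)-2-{4-[(1S,3aS,4R,6aS)-4-(4-hydroxy-3-methoxyphenyl)tetrahydro-1H,3H-furo[3,4-c]furan-1-yl]-2,6-dimethoxyphenoxy}propane-1,3-diol | COc1cc([C@@H]2OC[C@@H]3[C@H]2CO[C@@H]3c2cc(OC)c(O[C@H](CO)[C@H](O)c3cc(OC)c(O)c(OC)c3)c(OC)c2)ccc1O | target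

**Step count and risks**

Total step count: 18. Longest linear sequence: 17 steps (steps 1 to 14 and 16 to 18, from syringaldehyde); step 15 is a one-step side branch.

Steps most likely to fail:

1. Step 5. The process at risk is facial discrimination by the phosphoric acid with this electron-rich aldehyde and the ether-bearing boronate: an uncatalysed background allylboration would erode the enantiomeric purity while keeping the anti relationship. The fallback sets out from aldehyde 7 and returns at hydroxy aldehyde 12 (hence lactol 13 and, under the conditions of step 7, lactone 14). It builds the diad by an auxiliary-controlled syn aldol, which is the anti diad of 9 because the two carbon arms on C2 exchange their roles. (R)-4-Benzyloxazolidin-2-one is acylated (n-BuLi, pent-4-enoyl chloride, THF, −78 °C) to (R)-4-benzyl-3-(pent-4-enoyl)oxazolidin-2-one F1. Bu2BOTf and iPr2NEt convert it into the Z di-n-butylboron enolate F2, which adds to 7 to give the boron aldolate F3 and, after buffered peroxide work-up, the (2R,3R) syn aldol adduct F4. LiBH4 cleaves the auxiliary to the (1R,2S) 2-allyl-1,3-diol F5. Its primary hydroxyl is etherified (Ag2O, CH2Cl2) with 3,5-dimethoxy-4-(triisopropylsilyloxy)benzyl bromide F6, made from alcohol 3 by an Appel reaction (CBr4, PPh3), to give the pentenyl ether F7. Lemieux–Johnson cleavage of the terminal alkene (OsO4 catalytic, NaIO4, 2,6-lutidine, dioxane–water) then delivers 12.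

2. Step 14. The process at risk is acyl transfer in place of alkylation: the phenoxide or carbonate attacks an imide carbonyl of the base-sensitive chloroacetyl oxazolidinone, or the haloacetyl imide condenses with itself. The fallback sets out from phenol 22 and returns at imide 25, attaching the two-carbon unit first and the auxiliary afterwards. Phenol 22 is alkylated with methyl bromoacetate (K2CO3, acetone) to the methyl aryloxyacetate F8. This is saponified (LiOH, THF–water, work-up at pH 5 to 6) to the aryloxyacetic acid F9. Pivaloyl chloride and Et3N give the mixed pivalic anhydride F10, which acylates lithiated (S)-4-benzyloxazolidin-2-one (n-BuLi, THF, −78 °C) to give 25.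

3. Step 18. The process at risk is over-reduction during the double debenzylation: hydrogenolytic loss of the secondary benzylic hydroxyl of the side chain, or opening of an oxolane at a benzylic C–O bond, once the para-oxygens are unmasked. The fallback sets out from imide 25 and returns at target 31. It moves the only hydrogenolysis to a stage with a single benzyl ether and no side-chain carbinol, and ends with a fluoride deprotection; it does not remove the oxolane-opening risk, which remains at the single hydrogenolysis of 25. Imide 25 is debenzylated (H2, Pd/C (palladium on carbon), EtOAc) to the guaiacyl phenol imide F11, which is silylated (iPr3SiCl, imidazole, DMF) to the bis-silyl-ready imide F12. Its Z di-n-butylboron enolate F13 (Bu2BOTf, iPr2NEt) adds to the silyl-protected aldehyde 2 to give the boron aldolate F14 and, after work-up, the syn aldol adduct F15 with the same (2S,3R) sense as in step 16. LiBH4 gives the bis-silyl diol F16, and Bu4NF (THF, 0 °C) removes both aryl silyl ethers to give 31.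

**Further compounds**

F1 | step 5 | (R)-4-benzyl-3-(pent-4-enoyl)oxazolidin-2-one | C=CCCC(=O)N1[C@H](Cc2ccccc2)COC1=O
F2 | step 5 | Z di-n-butylboron enolate of F1 | C=CC/C=C(\OB(CCCC)CCCC)N1[C@H](Cc2ccccc2)COC1=O
F3 | step 5 | O-(di-n-butylboryl) aldolate of F4 | C=CC[C@@H](C(=O)N1[C@H](Cc2ccccc2)COC1=O)[C@@H](OB(CCCC)CCCC)c1ccc(OCc2ccccc2)c(OC)c1
F4 | step 5 | (R)-4-benzyl-3-{(2R)-2-[(R)-(4-benzyloxy-3-methoxyphenyl)(hydroxy)methyl]pent-4-enoyl}oxazolidin-2-one | C=CC[C@@H](C(=O)N1[C@H](Cc2ccccc2)COC1=O)[C@@H](O)c1ccc(OCc2ccccc2)c(OC)c1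
F5 | step 5 | (1R,2S)-2-allyl-1-(4-benzyloxy-3-methoxyphenyl)propane-1,3-diol | C=CC[C@@H](CO)[C@@H](O)c1ccc(OCc2ccccc2)c(OC)c1
F6 | step 5 | 3,5-dimethoxy-4-(triisopropylsilyloxy)benzyl bromide | COc1cc(CBr)cc(OC)c1O[Si](C(C)C)(C(C)C)C(C)C
F7 | step 5 | (1R,2S)-1-(4-benzyloxy-3-methoxyphenyl)-2-({[3,5-dimethoxy-4-(triisopropylsilyloxy)benzyl]oxy}methyl)pent-4-en-1-ol | C=CC[C@@H](COCc1cc(OC)c(O[Si](C(C)C)(C(C)C)C(C)C)c(OC)c1)[C@@H](O)c1ccc(OCc2ccccc2)c(OC)c1
F8 | step 14 | methyl {4-[(1S,3aS,4R,6aS)-4-(4-benzyloxy-3-methoxyphenyl)tetrahydro-1H,3H-furo[3,4-c]furan-1-yl]-2,6-dimethoxyphenoxy}acetate | COc1cc([C@@H]2OC[C@@H]3[C@H]2CO[C@@H]3c2cc(OC)c(OCC(=O)OC)c(OC)c2)ccc1OCc1ccccc1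
F9 | step 14 | {4-[(1S,3aS,4R,6aS)-4-(4-benzyloxy-3-methoxyphenyl)tetrahydro-1H,3H-furo[3,4-c]furan-1-yl]-2,6-dimethoxyphenoxy}acetic acid | COc1cc([C@@H]2OC[C@@H]3[C@H]2CO[C@@H]3c2cc(OC)c(OCC(=O)O)c(OC)c2)ccc1OCc1ccccc1
F10 | step 14 | mixed anhydride of F9 with pivalic acid | COc1cc([C@@H]2OC[C@@H]3[C@H]2CO[C@@H]3c2cc(OC)c(OCC(=O)OC(=O)C(C)(C)C)c(OC)c2)ccc1OCc1ccccc1
F11 | step 18 | (S)-4-benzyl-3-({4-[(1S,3aS,4R,6aS)-4-(4-hydroxy-3-methoxyphenyl)tetrahydro-1H,3H-furo[3,4-c]furan-1-yl]-2,6-dimethoxyphenoxy}acetyl)oxazolidin-2-one | COc1cc([C@@H]2OC[C@@H]3[C@H]2CO[C@@H]3c2cc(OC)c(OCC(=O)N3[C@@H](Cc4ccccc4)COC3=O)c(OC)c2)ccc1O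
F12 | step 18 | triisopropylsilyl ether of F11 at the guaiacyl oxygen | COc1cc([C@@H]2OC[C@@H]3[C@H]2CO[C@@H]3c2cc(OC)c(OCC(=O)N3[C@@H](Cc4ccccc4)COC3=O)c(OC)c2)ccc1O[Si](C(C)C)(C(C)C)C(C)C
F13 | step 18 | Z di-n-butylboron enolate of F12 | COc1cc([C@@H]2OC[C@@H]3[C@H]2CO[C@@H]3c2cc(OC)c(O/C=C(\OB(CCCC)CCCC)N3[C@@H](Cc4ccccc4)COC3=O)c(OC)c2)ccc1O[Si](C(C)C)(C(C)C)C(C)C
F14 | step 18 | O-(di-n-butylboryl) aldolate of F15 | COc1cc([C@@H]2OC[C@@H]3[C@H]2CO[C@@H]3c2cc(OC)c(O[C@H](C(=O)N3[C@@H](Cc4ccccc4)COC3=O)[C@H](OB(CCCC)CCCC)c3cc(OC)c(O[Si](C(C)C)(C(C)C)C(C)C)c(OC)c3)c(OC)c2)ccc1O[Si](C(C)C)(C(C)C)C(C)C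
F15 | step 18 | (2S,3R) syn aldol adduct of F12 with aldehyde 2 (both aryl oxygens silylated) | COc1cc([C@@H]2OC[C@@H]3[C@H]2CO[C@@H]3c2cc(OC)c(O[C@H](C(=O)N3[C@@H](Cc4ccccc4)COC3=O)[C@H](O)c3cc(OC)c(O[Si](C(C)C)(C(C)C)C(C)C)c(OC)c3)c(OC)c2)ccc1O[Si](C(C)C)(C(C)C)C(C)C
F16 | step 18 | bis(triisopropylsilyl) ether of target 31 at both phenol oxygens | COc1cc([C@@H]2OC[C@@H]3[C@H]2CO[C@@H]3c2cc(OC)c(O[C@H](CO)[C@H](O)c3cc(OC)c(O[Si](C(C)C)(C(C)C)C(C)C)c(OC)c3)c(OC)c2)ccc1O[Si](C(C)C)(C(C)C)C(C)C
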